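**Plan**

1. Retrosynthesis: the C3 formyl group is traced back to a methyl ester and the three hydroxyls to two methoxymethyl (MOM) ethers and one triethylsilyl ether; the furan is then cut at O1–C7a and C3–C3a in one operation.
2. Enabling feature: in ring A the C3a–C7a bond lies between the C4 oxygen and C7–H, so the aryne across it is a 3-alkoxyaryne that accepts an oxygen nucleophile at C7a and a carbon electrophile at C3a. The partner, supplying O1, C2 and C3, is the phenyliodonium ylide of the ring-B β-keto ester.
3. Ring A (steps 1–8): 3-methoxyphenol is MOM-protected; three directed ortho-metalations then attach the C5 side chain (prenylation, then hydration), the C3a oxygen and the C7a silicon, each at a position fixed by the directing groups, and give the silyl triflate.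
4. Ring B (steps 9–11): MOM protection of the acetophenone, Claisen condensation with dimethyl carbonate, ylide formation with PhI(OAc)2.
5. Forward order: the two arenes are joined and the furan, the only ring made, closes in step 12; ester to alcohol to aldehyde (steps 13 and 14); acid removes the three protecting groups (step 15).
6. Stereochemistry: the target has no stereocentre and none is created on the way.

Key step: step 12

Remark on the chemistry: the phenols are carried as MOM ethers (they direct the ring-A lithiations, are inert to fluoride and need no hydrogenolysis next to the aldehyde), and the ylide is used as its methyl ester so that it can be made in methanol.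

**Route**

Step 1
Reactants: 1 3-methoxyphenol
Product: 2 1-methoxy-3-(methoxymethoxy)benzene
Conditions: NaH, DMF, 0 °C; MOMCl, 0 °C to rt
Reagents that add atoms: chloromethyl methyl ether, COCCl
Why: Williamson-type O-alkylation of the sodium phenoxide by the α-chloro ether is fast and clean, and the acetal formed is the directing group for the metalations that follow.

Step 2
Reactants: 2 1-methoxy-3-(methoxymethoxy)benzene
Product: 4 1-methoxy-3-(methoxymethoxy)-2-(3-methylbut-2-en-1-yl)benzene, via aryllithium 3 (not isolated)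
Conditions: n-BuLi, THF, 0 °C; CuI (cat.), prenyl bromide, −78 °C to rt
Reagents that add atoms: prenyl bromide (1-bromo-3-methylbut-2-ene), CC(C)=CCBr
Why: Directed ortho-metalation occurs at the carbon between the two oxygens, where both ether groups coordinate lithium, and the aryllithium is allylated at the primary carbon of prenyl bromide under CuI catalysis (SN2 allylic alkylation).

Step 3
Reactants: 4 1-methoxy-3-(methoxymethoxy)-2-(3-methylbut-2-en-1-yl)benzene
Product: 5 4-[2-methoxy-6-(methoxymethoxy)phenyl]-2-methylbutan-2-ol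
Conditions: Co(acac)2 (cat.), PhSiH3, O2 (1 atm), THF, rt
Reagents that add atoms: dioxygen, O=O
Why: Mukaiyama hydration: a cobalt hydride transfers a hydrogen atom to the trisubstituted alkene, O2 traps the tertiary radical and the silane reduces the peroxide, so the Markovnikov tertiary alcohol results without touching the acetal; no stereocentre is formed.

Step 4
Reactants: 5 4-[2-methoxy-6-(methoxymethoxy)phenyl]-2-methylbutan-2-ol
Product: 6 triethyl({4-[2-methoxy-6-(methoxymethoxy)phenyl]-2-methylbutan-2-yl}oxy)silane
Conditions: TESOTf, 2,6-lutidine, CH2Cl2, −78 to 0 °C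
Reagents that add atoms: triethylsilyl trifluoromethanesulfonate, CC[Si](CC)(CC)OS(=O)(=O)C(F)(F)F
Why: Silyl ether formation with a silyl triflate and a hindered pyridine base is fast at low temperature even for a tertiary alcohol, well before the triflate can activate the aryl acetal; the ether masks the alcohol against the organolithium and triflating reagents to come.

Step 5
Reactants: 6 triethyl({4-[2-methoxy-6-(methoxymethoxy)phenyl]-2-methylbutan-2-yl}oxy)silane
Product: 9 4-methoxy-2-(methoxymethoxy)-3-[3-methyl-3-(triethylsilyloxy)butyl]phenol, via aryllithium 7 (not isolated), via dimethyl arylboronate 8 (not isolated)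
Conditions: n-BuLi, TMEDA, Et2O, 0 °C; B(OMe)3, −78 °C to rt; H2O2 (30% aq), NaOH, 0 °C
Reagents that add atoms: hydrogen peroxide, OO; trimethyl borate, COB(OC)OC (its boron and methoxy groups are carried only by 8)
Why: Directed ortho-metalation, borylation and oxidation: the MOM ether is a stronger director than methoxy and has a single free ortho carbon (the future C3a), and hydroperoxide oxidises the aryl boronate to the phenol by 1,2-migration of the aryl group from boron to oxygen.

Step 6
Reactants: 9 4-methoxy-2-(methoxymethoxy)-3-[3-methyl-3-(triethylsilyloxy)butyl]phenol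
Product: 10 4-methoxy-2-(methoxymethoxy)-3-[3-methyl-3-(triethylsilyloxy)butyl]phenyl N-(propan-2-yl)carbamate
Conditions: i-PrNCO, Et3N (cat.), CH2Cl2, rt
Reagents that add atoms: isopropyl isocyanate, CC(C)N=C=O
Why: Amine-catalysed addition of the phenol to the isocyanate gives the secondary carbamate, which directs the next metalation and can later be removed under mild base.

Step 7
Reactants: 10 4-methoxy-2-(methoxymethoxy)-3-[3-methyl-3-(triethylsilyloxy)butyl]phenyl N-(propan-2-yl)carbamate
Product: 14 4-methoxy-2-(methoxymethoxy)-3-[3-methyl-3-(triethylsilyloxy)butyl]-6-(trimethylsilyl)phenyl N-(propan-2-yl)carbamate, via N-silyl carbamate 11 (not isolated), via lithiated N-silyl carbamate 12 (not isolated), via C-silylated N-silyl carbamate 13 (not isolated)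
Conditions: TBSOTf, TMEDA, Et2O, 0 °C to rt; n-BuLi, TMEDA, −78 °C; TMSCl, −78 °C to rt; cold NaHSO4 (aq) work-up
Reagents that add atoms: chlorotrimethylsilane, C[Si](C)(C)Cl; tert-butyldimethylsilyl trifluoromethanesulfonate, CC(C)(C)[Si](C)(C)OS(=O)(=O)C(F)(F)F (its silyl group is carried only by 11, 12 and 13)
Why: Directed ortho-metalation of a carbamate: silylation on nitrogen removes the acidic N–H and blocks anionic Fries-type migration, the carbamate then directs n-BuLi to its only free ortho carbon (the future C7a, since the other ortho carbon bears the MOM ether), chlorotrimethylsilane traps the aryllithium, and the N-silyl group is hydrolysed on work-up.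

Step 8
Reactants: 14 4-methoxy-2-(methoxymethoxy)-3-[3-methyl-3-(triethylsilyloxy)butyl]-6-(trimethylsilyl)phenyl N-(propan-2-yl)carbamate
Product: 16 4-methoxy-2-(methoxymethoxy)-3-[3-methyl-3-(triethylsilyloxy)butyl]-6-(trimethylsilyl)phenyl trifluoromethanesulfonate, via silylphenol 15 (not isolated)
Conditions: DBU, Et2NH, MeCN, 40 °C; then PhNTf2, rt
Reagents that add atoms: N-phenylbis(trifluoromethanesulfonimide), O=S(=O)(N(c1ccccc1)S(=O)(=O)C(F)(F)F)C(F)(F)F
Why: Base-induced E1cB cleavage of the secondary carbamate releases isopropyl isocyanate, which diethylamine captures as a urea, and the phenoxide is triflated in the same flask by the mild triflyl donor PhNTf2, which leaves the aryl–silicon bond, the acetal and the silyl ether alone.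

Step 9
Reactants: 17 1-(4-hydroxy-2-methoxyphenyl)ethanone
Product: 18 1-[2-methoxy-4-(methoxymethoxy)phenyl]ethanone
Conditions: NaH (1 equiv), DMF, 0 °C; MOMCl, 0 °C to rt
Reagents that add atoms: chloromethyl methyl ether, COCCl
Why: Williamson-type O-alkylation of the acidic para-acyl phenoxide; one equivalent of NaH at 0 °C deprotonates the phenol and not the methyl ketone.

Step 10
Reactants: 18 1-[2-methoxy-4-(methoxymethoxy)phenyl]ethanone
Product: 19 methyl 3-[2-methoxy-4-(methoxymethoxy)phenyl]-3-oxopropanoate
Conditions: NaH, (MeO)2CO, THF, reflux; AcOH quench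
Reagents that add atoms: dimethyl carbonate, COC(=O)OC
Why: Crossed Claisen condensation: the ketone enolate is acylated by dimethyl carbonate, and irreversible deprotonation of the β-keto ester formed drives the reaction.

Step 11
Reactants: 19 methyl 3-[2-methoxy-4-(methoxymethoxy)phenyl]-3-oxopropanoate
Product: 20 methyl 3-[2-methoxy-4-(methoxymethoxy)phenyl]-3-oxo-2-(phenyliodonio)propanoate ylide
Conditions: PhI(OAc)2, KOH, MeOH, 0 °C
Reagents that add atoms: (diacetoxyiodo)benzene, CC(=O)OI(OC(C)=O)c1ccccc1
Why: Condensation of the active methylene compound with PhI(OAc)2 under base (exchange of both acetate ligands at trivalent iodine) is the standard preparation of phenyliodonium ylides of 1,3-dicarbonyl compounds; methanol matches the methyl ester, so transesterification is excluded, and the ylide is used without delay.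

Step 12
Reactants: 16 4-methoxy-2-(methoxymethoxy)-3-[3-methyl-3-(triethylsilyloxy)butyl]-6-(trimethylsilyl)phenyl trifluoromethanesulfonate; 20 methyl 3-[2-methoxy-4-(methoxymethoxy)phenyl]-3-oxo-2-(phenyliodonio)propanoate ylide
Product: 22 methyl 6-methoxy-2-[2-methoxy-4-(methoxymethoxy)phenyl]-4-(methoxymethoxy)-5-[3-methyl-3-(triethylsilyloxy)butyl]-1-benzofuran-3-carboxylate, via aryne 21 (not isolated)
Conditions: CsF, MeCN, rt (ylide in excess)
Reagents that add atoms: none
Why: Fluoride removes the trimethylsilyl group of 16 and the adjacent triflate departs, so aryne 21 forms under neutral conditions at room temperature; the ketone-enolate oxygen of ylide 20 adds to C7a, and the aryl anion left at C3a attacks the ylide carbon through the trivalent iodine centre (ligand coupling) with loss of iodobenzene. The closest known reaction type is the CsF-mediated annulation of arynes from 2-(trimethylsilyl)aryl triflates with phenyliodonium ylides of 1,3-diketones and β-keto esters, which gives 3-acylbenzofurans and benzofuran-3-carboxylates. The furan, the only ring formed, closes in a stepwise (3+2) mode: O1–C7a by intermolecular nucleophilic addition, then C3–C3a by an intramolecular five-membered ring closure of the aryl carbanion onto the iodonium-bearing carbon, which gives the aromatic heterocycle directly. No stereocentre is created. The selectivity needed is the direction of addition to the unsymmetrical aryne, and the C4 MOM ether next to C3a secures it: its inductive effect and the distortion it imposes on the aryne stabilise negative charge at C3a, so the oxygen nucleophile attacks the remote carbon C7a, as nucleophiles do with other 3-alkoxyarynes. The ketone oxygen, not the ester oxygen, is the nucleophilic end of the ylide, so ring B arrives on C2 and the ester on C3.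

Step 13
Reactants: 22 methyl 6-methoxy-2-[2-methoxy-4-(methoxymethoxy)phenyl]-4-(methoxymethoxy)-5-[3-methyl-3-(triethylsilyloxy)butyl]-1-benzofuran-3-carboxylate
Product: 23 {6-methoxy-2-[2-methoxy-4-(methoxymethoxy)phenyl]-4-(methoxymethoxy)-5-[3-methyl-3-(triethylsilyloxy)butyl]-1-benzofuran-3-yl}methanol
Conditions: i-Bu2AlH, CH2Cl2, −78 to 0 °C; KNaC4H4O6 (aq) work-up
Reagents that add atoms: none
Why: Hydride reduction of the ester by i-Bu2AlH goes to the primary alcohol and does not affect the acetals, the silyl ether or the benzofuran; the neutral tartrate work-up protects the ionisable 3-(hydroxymethyl)benzofuran.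

Step 14
Reactants: 23 {6-methoxy-2-[2-methoxy-4-(methoxymethoxy)phenyl]-4-(methoxymethoxy)-5-[3-methyl-3-(triethylsilyloxy)butyl]-1-benzofuran-3-yl}methanol
Product: 24 6-methoxy-2-[2-methoxy-4-(methoxymethoxy)phenyl]-4-(methoxymethoxy)-5-[3-methyl-3-(triethylsilyloxy)butyl]-1-benzofuran-3-carbaldehyde
Conditions: MnO2 (activated, excess), CH2Cl2, rt
Reagents that add atoms: none
Why: MnO2 oxidises benzylic-type alcohols selectively under neutral conditions, so the heteroaryl carbinol gives the aldehyde without over-oxidation.

Step 15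
Reactants: 24 6-methoxy-2-[2-methoxy-4-(methoxymethoxy)phenyl]-4-(methoxymethoxy)-5-[3-methyl-3-(triethylsilyloxy)butyl]-1-benzofuran-3-carbaldehyde
Product: 25 4-hydroxy-2-(4-hydroxy-2-methoxyphenyl)-5-(3-hydroxy-3-methylbutyl)-6-methoxy-1-benzofuran-3-carbaldehyde
Conditions: HCl (2 M aq), MeOH–THF, 40 °C
Reagents that add atoms: none
Why: Acid-catalysed hydrolysis of the two aryl methoxymethyl acetals and solvolysis of the tertiary triethylsilyl ether occur together under dilute acid, conditions under which a tertiary aliphatic alcohol ionises only slowly; the product has no stereocentre.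

**Compound list**

1 | 3-methoxyphenol | COc1cccc(O)c1 | starting material
2 | 1-methoxy-3-(methoxymethoxy)benzene | COCOc1cccc(OC)c1 | intermediate
3 | [2-methoxy-6-(methoxymethoxy)phenyl]lithium (not isolated) | [Li]c1c(OC)cccc1OCOC | intermediate
4 | 1-methoxy-3-(methoxymethoxy)-2-(3-methylbut-2-en-1-yl)benzene | COCOc1cccc(OC)c1CC=C(C)C | intermediate
5 | 4-[2-methoxy-6-(methoxymethoxy)phenyl]-2-methylbutan-2-ol | COCOc1cccc(OC)c1CCC(C)(C)O | intermediate
6 | triethyl({4-[2-methoxy-6-(methoxymethoxy)phenyl]-2-methylbutan-2-yl}oxy)silane | COCOc1cccc(OC)c1CCC(C)(C)O[Si](CC)(CC)CC | intermediate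
7 | {4-methoxy-2-(methoxymethoxy)-3-[3-methyl-3-(triethylsilyloxy)butyl]phenyl}lithium (not isolated) | [Li]c1ccc(OC)c(CCC(C)(C)O[Si](CC)(CC)CC)c1OCOC | intermediate
8 | dimethyl {4-methoxy-2-(methoxymethoxy)-3-[3-methyl-3-(triethylsilyloxy)butyl]phenyl}boronate (not isolated) | COB(OC)c1ccc(OC)c(CCC(C)(C)O[Si](CC)(CC)CC)c1OCOC | intermediate
9 | 4-methoxy-2-(methoxymethoxy)-3-[3-methyl-3-(triethylsilyloxy)butyl]phenol | Oc1ccc(OC)c(CCC(C)(C)O[Si](CC)(CC)CC)c1OCOC | intermediate
10 | 4-methoxy-2-(methoxymethoxy)-3-[3-methyl-3-(triethylsilyloxy)butyl]phenyl N-(propan-2-yl)carbamate | CC(C)NC(=O)Oc1ccc(OC)c(CCC(C)(C)O[Si](CC)(CC)CC)c1OCOC | intermediate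
11 | 4-methoxy-2-(methoxymethoxy)-3-[3-methyl-3-(triethylsilyloxy)butyl]phenyl N-(tert-butyldimethylsilyl)-N-(propan-2-yl)carbamate (not isolated) | CC(C)N(C(=O)Oc1ccc(OC)c(CCC(C)(C)O[Si](CC)(CC)CC)c1OCOC)[Si](C)(C)C(C)(C)C | intermediate
12 | 6-lithio derivative of 11 (not isolated) | CC(C)N(C(=O)Oc1c([Li])cc(OC)c(CCC(C)(C)O[Si](CC)(CC)CC)c1OCOC)[Si](C)(C)C(C)(C)C | intermediate
13 | 6-(trimethylsilyl) derivative of 11 (not isolated) | CC(C)N(C(=O)Oc1c([Si](C)(C)C)cc(OC)c(CCC(C)(C)O[Si](CC)(CC)CC)c1OCOC)[Si](C)(C)C(C)(C)C | intermediate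
14 | 4-methoxy-2-(methoxymethoxy)-3-[3-methyl-3-(triethylsilyloxy)butyl]-6-(trimethylsilyl)phenyl N-(propan-2-yl)carbamate | CC(C)NC(=O)Oc1c([Si](C)(C)C)cc(OC)c(CCC(C)(C)O[Si](CC)(CC)CC)c1OCOC | intermediate
15 | 4-methoxy-2-(methoxymethoxy)-3-[3-methyl-3-(triethylsilyloxy)butyl]-6-(trimethylsilyl)phenol (not isolated) | Oc1c([Si](C)(C)C)cc(OC)c(CCC(C)(C)O[Si](CC)(CC)CC)c1OCOC | intermediate
16 | 4-methoxy-2-(methoxymethoxy)-3-[3-methyl-3-(triethylsilyloxy)butyl]-6-(trimethylsilyl)phenyl trifluoromethanesulfonate | FC(F)(F)S(=O)(=O)Oc1c([Si](C)(C)C)cc(OC)c(CCC(C)(C)O[Si](CC)(CC)CC)c1OCOC | intermediate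
17 | 1-(4-hydroxy-2-methoxyphenyl)ethanone | COc1cc(O)ccc1C(C)=O | starting material
18 | 1-[2-methoxy-4-(methoxymethoxy)phenyl]ethanone | COCOc1ccc(C(C)=O)c(OC)c1 | intermediate
19 | methyl 3-[2-methoxy-4-(methoxymethoxy)phenyl]-3-oxopropanoate | COCOc1ccc(C(=O)CC(=O)OC)c(OC)c1 | intermediate
20 | methyl 3-[2-methoxy-4-(methoxymethoxy)phenyl]-3-oxo-2-(phenyliodonio)propanoate ylide | COCOc1ccc(C(=O)[C-]([I+]c2ccccc2)C(=O)OC)c(OC)c1 | intermediate
21 | 5-methoxy-3-(methoxymethoxy)-4-[3-methyl-3-(triethylsilyloxy)butyl]-1,2-didehydrobenzene (aryne, not isolated) | COCOC1=C(CCC(C)(C)O[Si](CC)(CC)CC)C(OC)=CC#C1 | intermediate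
22 | methyl 6-methoxy-2-[2-methoxy-4-(methoxymethoxy)phenyl]-4-(methoxymethoxy)-5-[3-methyl-3-(triethylsilyloxy)butyl]-1-benzofuran-3-carboxylate | COC(=O)c1c(-c2ccc(OCOC)cc2OC)oc2cc(OC)c(CCC(C)(C)O[Si](CC)(CC)CC)c(OCOC)c12 | intermediate
23 | {6-methoxy-2-[2-methoxy-4-(methoxymethoxy)phenyl]-4-(methoxymethoxy)-5-[3-methyl-3-(triethylsilyloxy)butyl]-1-benzofuran-3-yl}methanol | OCc1c(-c2ccc(OCOC)cc2OC)oc2cc(OC)c(CCC(C)(C)O[Si](CC)(CC)CC)c(OCOC)c12 | intermediate
24 | 6-methoxy-2-[2-methoxy-4-(methoxymethoxy)phenyl]-4-(methoxymethoxy)-5-[3-methyl-3-(triethylsilyloxy)butyl]-1-benzofuran-3-carbaldehyde | O=Cc1c(-c2ccc(OCOC)cc2OC)oc2cc(OC)c(CCC(C)(C)O[Si](CC)(CC)CC)c(OCOC)c12 | intermediate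
25 | 4-hydroxy-2-(4-hydroxy-2-methoxyphenyl)-5-(3-hydroxy-3-methylbutyl)-6-methoxy-1-benzofuran-3-carbaldehyde | COc1cc(O)ccc1-c1oc2cc(OC)c(CCC(C)(C)O)c(O)c2c1C=O | target

**Step count and risks**

Total: 15 steps. Longest linear sequence: 12 steps (steps 1–8, then 12–15); ring B joins after 3 steps (9–11).

Step 12 (most likely to fail). The ambident ylide may bond to the aryne through carbon instead of the ketone oxygen, or the aryl anion at C3a may be protonated by the medium before it closes the ring. The acyclic ylide may also decompose faster than the hindered silyl triflate releases the aryne. In each case regiocontrol or ring closure is lost. The fallback sets out from 16 and comes back at 22; it keeps the aryne for the ring-A regiochemistry but assembles the furan by alkyne oxypalladation instead of the (3+2) annulation. CsF in DMF generates the same aryne, which inserts into the formamide C=O bond with the amide oxygen going to C7a (an oxygen-only nucleophile). Aqueous hydrolysis gives 2-hydroxy-4-methoxy-6-(methoxymethoxy)-5-[3-methyl-3-(triethylsilyloxy)butyl]benzaldehyde F1. Seyferth–Gilbert homologation with dimethyl (1-diazo-2-oxopropyl)phosphonate (K2CO3, MeOH) converts the aldehyde into 2-ethynyl-5-methoxy-3-(methoxymethoxy)-4-[3-methyl-3-(triethylsilyloxy)butyl]phenol F2. Sonogashira coupling (Pd(PPh3)2Cl2, CuI, Et3N, rt) with 1-iodo-2-methoxy-4-(methoxymethoxy)benzene F3, made from commercial 4-iodo-3-methoxyphenol with NaH and MOMCl, gives 5-methoxy-2-{[2-methoxy-4-(methoxymethoxy)phenyl]ethynyl}-3-(methoxymethoxy)-4-[3-methyl-3-(triethylsilyloxy)butyl]phenol F4. Oxidative methoxycarbonylative cyclisation of this 2-alkynylphenol (PdCl2 cat., CuCl2, NaOAc, CO 1 atm, MeOH, rt) closes O1–C2 and places the methyl ester on C3, which is compound 22.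

Step 15. Once the silyl ether is lost, acid can ionise the side-chain tertiary alcohol; capture of the cation by the neighbouring C4 phenol (chroman formation) or elimination would then compete with the slower cleavage of the ring-B acetal. The fallback sets out from 24 and comes back at 25, and it stages the unmasking so that phenol and free tertiary alcohol never meet acid. TMSOTf and 2,2′-bipyridyl in CH2Cl2 at 0 °C exchange the two aryl methoxymethyl groups for trimethylsilyl groups without Brønsted acid while the tertiary alcohol stays silylated. Water then gives 4-hydroxy-2-(4-hydroxy-2-methoxyphenyl)-6-methoxy-5-[3-methyl-3-(triethylsilyloxy)butyl]-1-benzofuran-3-carbaldehyde F5. Bu4NF buffered with AcOH in THF removes the triethylsilyl group and delivers 25.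

Step 2. Allylation of the hindered aryllithium can be eroded by attack at the tertiary end of the allyl system (SN2′), by halogen–lithium exchange and by coupling of prenyl bromide with itself. The fallback sets out from 2 and comes back at 5, so it also bypasses step 3, and it builds the side chain by cross-coupling. The same lithiation of 2 is quenched with I2 to give 2-iodo-1-methoxy-3-(methoxymethoxy)benzene F6. Sonogashira coupling with 2-methylbut-3-yn-2-ol (Pd(PPh3)2Cl2, CuI, Et3N, 60 °C) gives 4-[2-methoxy-6-(methoxymethoxy)phenyl]-2-methylbut-3-yn-2-ol F7. Hydrogenation of the alkyne (H2, Pd/C, EtOAc) saturates the chain and gives alcohol 5 with the acetal intact.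

**Further compounds**

F1 | step 12 | 2-hydroxy-4-methoxy-6-(methoxymethoxy)-5-[3-methyl-3-(triethylsilyloxy)butyl]benzaldehyde | O=Cc1c(O)cc(OC)c(CCC(C)(C)O[Si](CC)(CC)CC)c1OCOC
F2 | step 12 | 2-ethynyl-5-methoxy-3-(methoxymethoxy)-4-[3-methyl-3-(triethylsilyloxy)butyl]phenol | C#Cc1c(O)cc(OC)c(CCC(C)(C)O[Si](CC)(CC)CC)c1OCOC
F3 | step 12 | 1-iodo-2-methoxy-4-(methoxymethoxy)benzene | COCOc1ccc(I)c(OC)c1
F4 | step 12 | 5-methoxy-2-{[2-methoxy-4-(methoxymethoxy)phenyl]ethynyl}-3-(methoxymethoxy)-4-[3-methyl-3-(triethylsilyloxy)butyl]phenol | COCOc1ccc(C#Cc2c(O)cc(OC)c(CCC(C)(C)O[Si](CC)(CC)CC)c2OCOC)c(OC)c1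
F5 | step 15 | 4-hydroxy-2-(4-hydroxy-2-methoxyphenyl)-6-methoxy-5-[3-methyl-3-(triethylsilyloxy)butyl]-1-benzofuran-3-carbaldehyde | COc1cc(O)ccc1-c1oc2cc(OC)c(CCC(C)(C)O[Si](CC)(CC)CC)c(O)c2c1C=O
F6 | step 2 | 2-iodo-1-methoxy-3-(methoxymethoxy)benzene | COCOc1cccc(OC)c1I
F7 | step 2 | 4-[2-methoxy-6-(methoxymethoxy)phenyl]-2-methylbut-3-yn-2-ol | COCOc1cccc(OC)c1C#CC(C)(C)O
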